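**Remarks.** Numbering follows the bicyclo[8.4.0]tetradecane skeleton of the target for every intermediate: ten-membered ring C1–C10; ring A = C10–C11–C12–C13–C14–C1; C16 = the methylene carbon on C7. The β face of ring A is the face that carries the C1 and C10 side arms (C2 and C9). Where a name carries no descriptor, the ring A centres C1, C10, C11 and C14 have the configuration written in the SMILES, which is that of the target. Assumption: centres that are later removed or reset (C5 of the sulfones, C9 of 13, C6 of 27) are carried as epimer mixtures and are written without a descriptor.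

## Analysis of the target

Compound 30 is a eunicellane-type bicyclo[8.4.0]tetradecane. A cyclohexane (ring A) is cis-fused through C1 and C10 to a ten-membered carbocycle that holds a Z trisubstituted alkene (C2=C3, methyl on C3), an exocyclic methylene on C7 and secondary acetates on C6 and C9. It has six stereocentres, (1S,6R,9R,10S,11R,14R). Four are contiguous on ring A: C14 (isopropyl α), C1 and C10 (hydrogens cis, side arms β) and C11 (methyl β, hydroxyl α, trans to the C9 arm). C9 lies next to the ring fusion. C6 is insulated from all the others by C7 and C8, so it cannot be set by relay from ring A. The sensitive groups are the allylic C6 acetate beside the methylene, the free tertiary C11 alcohol, and two alkenes facing each other across a medium ring, which invites transannular reactions under acid or electrophiles. Whenever C9 is a carbonyl on the way, C10–H is its α-hydrogen and the C11 oxygen sits β to it, so enolisation toward C10 means epimerisation of the ring fusion or β-elimination. The hard part is the ten-membered ring: an end-to-end closure pays for entropy and transannular strain and leaves the C2=C3 geometry open. The strategy rests on one feature: C6, C7(=C16H2) and C8 form a 2-methylenepropane-1,3-diyl unit between C5 and C9. Taking it out leaves a C5–C9 bond and a seven-membered ring C9–C10–C1–C2–C3–C4–C5 fused to ring A, in which the C2=C3 double bond can only be Z.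

## Retrosynthetic reasoning

**C6 oxygen (30 ⇒ 29 ⇒ 28 ⇒ 27 ⇒ 26).** The C6 acetate goes back to the allylic alcohol 29, this to the α-methylene ketone 28, and 28 through the epimeric alcohols 27 to 26, which has no oxygen on C6. C6 is remote from every other stereocentre, so its configuration is left to a catalyst-controlled 1,2-reduction of 28. The oxygen itself comes from a selenium-mediated allylic oxidation of the exocyclic methylene of 26. C6 is the allylic methylene to aim at, because C8 is deactivated by the neighbouring acetoxy-bearing C9. The forward reaction has to prefer the unhindered methylene over the ring alkene C2=C3.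

**C9 and C5 adjustment (26 ⇒ 25 ⇒ 24 ⇒ 23 ⇒ 22).** The C11 hydroxyl is protected again as its methoxymethyl ether (25), the C9 acetate is taken back to the alcohol 24, C5–H is replaced by phenylsulfonyl (23) and the C9 carbinol becomes the ketone 22. This leads straight to the ring-expansion product. The sulfone is only the anion-stabilising group and leaves by electron transfer. C9 is set by a catalyst-controlled reduction, because the preferred face of a flexible ten-membered ketone cannot be predicted. The acetal on C11 is needed only while C9 is a carbonyl, so it is removed before the acid-labile allylic C6 oxygen exists.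

**Key disconnection (22 ⇒ 19).** The C8–C9 bond is cut and the C5–C9 bond is restored, which contracts the ten-membered ring to the cycloheptenone 19 carrying the three carbons C6–C7–C8 as a silylmethylallyl group on C5. The cut is made here because C5 (sulfone) and C9 (ketone) flank exactly the 2-methylenepropane-1,3-diyl unit. The ten-membered ring is then never closed end to end, and the Z alkene is already secured in a small ring. In the forward sense, fluoride must trigger allyl transfer to C9 and the resulting alkoxide must break C5–C9.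

**C5–C6 bond (19 ⇒ 17 + 18).** The quaternary C5 is disconnected to the cyclic β-keto sulfone 17 and the allylic chloride 18. C5 is the only strongly acidic position of 17, so a carbonate base is enough and C10 is not touched.

**C2=C3 and C4–C5 bonds (17 ⇒ 16 ⇒ 14 + 15).** The ring alkene is opened to the vinyl group on C1 and a methallyl group on C5 (16), a metathesis pair for a seven-membered ring in which only the Z alkene can form. The methallyl group comes from alkylation of the β-keto sulfone 14 with 15.

**C5–C9 bond (14 ⇒ 13 ⇒ 11 + 12; 11 ⇒ 10 ⇒ 9).** The keto sulfone is cut between C5 and C9 to the aldehyde 11 and the sulfone 12 (addition, then oxidation of 13). The aldehyde comes from the silyl-protected primary alcohol 9 by way of 10, so that C9 keeps a low oxidation level until the base-sensitive β-alkoxy carbonyl is needed.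

**C11 carbinol (9 ⇒ 8 ⇒ 7 ⇒ 6 ⇒ 5).** The tertiary alcohol is traced to the C11=C12 alkene of 6 through the epoxide 7. The C10 arm, pseudoaxial to avoid allylic strain with the C11 methyl, blocks the β face, so the oxygen arrives α, and hydride opening at C12 leaves it on C11. The vinyl group of 6 comes from the aldehyde 5 by methylenation.

**Ring A (5 ⇒ 3 + 4; 3 ⇒ 2 ⇒ 1).** Cutting C1–C10 and C13–C14 gives the enal 4 and the diene 3 for a catalytic asymmetric Diels–Alder reaction. This sets C1, C10 and C14 in one step and delivers C2 and C9 as differentiated handles. The diene 3 comes from the enynol 1 by silylation and semi-hydrogenation.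

## Alternatives that were turned down

Alternative 1: catalytic asymmetric Diels–Alder reaction as the governing step.
- Disconnection: C1–C10 and C13–C14. Ring A is made from 4 and 3.
- Forward key step: an iminium-catalysed endo [4+2] cycloaddition gives the aldehyde A1, which is the same compound as 5.
- For it: one catalytic step sets three contiguous stereocentres from two cheap achiral partners and leaves an aldehyde (C2) and a protected carbinol (C9) to build on.
- Against it: it solves only ring A. C11, the chain C3–C8, the ten-membered ring, the Z alkene and both carbinols remain open. From A1 the obvious continuation is to grow both arms and close the ten-membered ring end to end, where ring strain and E/Z control are at their worst.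
- Comparison: on ring A it is equal, since the chosen route uses the same cycloaddition as step 3 and shares its regiochemical risk. The chosen strategy adds the answer to the medium ring by closing a seven-membered ring and expanding it.

Alternative 2: Wittig–Still [2,3] ring contraction.
- Disconnection: C9–C10, with the future C11 methyl carbon (C20) bound through oxygen to C9 in the thirteen-membered stannylmethyl allyl ether A2.
- Forward key step: n-BuLi exchanges tin for lithium, and the α-alkoxy carbanion shifts across C10=C11 to give the ten-membered alcohol A3.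
- For it: a thirteen-membered ether is easier to close than a ten-membered carbocycle. The shift forms C9–C10 and creates C9 and C10 together in an ordered five-membered transition state. The C6 oxygen is carried in from the start.
- Where it is stronger: the C6 oxygen is present early, whereas the chosen route must introduce it late by allylic oxidation.
- Against it: A2 needs a long linear preparation ending in a macrocyclisation. The sense of induction at C9 and C10 depends on the conformation of the macrocycle and cannot be predicted, and a [1,2] shift competes. A3 still needs ketal removal and methylenation at C7 and a stereoselective hydration of the C11 methylene beside two other alkenes.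
- Comparison: the chosen strategy offers a short, stereochemically settled precursor and a ring expansion in which no stereocentre is at stake.

Alternative 3: anionic oxy-Cope ring expansion.
- Disconnection: C4–C5 is cut and C2–C7 restored, which leads to the cis-decalin carbinol A4 with vinyl on C7 and isopropenyl on C2.
- Forward key step: KH and 18-crown-6 give the alkoxide, and the [3,3] shift opens ring B to the ten-membered C7 ketone A5 through its C6=C7 enolate.
- For it: a decalin is easy to assemble, and the shift forms the medium ring without a cyclisation.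
- Where it is stronger: the enolate is formed regiospecifically toward C6, so the C6 oxygen could be introduced directly there. This is cleaner than the allylic oxidation of the chosen route.
- Against it: A4 carries seven stereocentres, including a tertiary carbinol whose vinyl group must be cis to the isopropenyl group. The Z geometry of C2=C3 depends on one transition-state arrangement with the C1–C2 bond pseudoaxial. Under the strongly basic conditions the product ketone can enolise toward C8 and expel the C9 ether. C7 must still be methylenated next to an oxygenated C6.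
- Comparison: the chosen strategy offers a much shorter way to its precursor and a Z alkene fixed by ring size rather than by a transition state.

Key step: step 15

## Route

Step 1
Reactants: 1 (2E)-3-methylpent-2-en-4-yn-1-ol
Product: 2 tert-butyl{[(2E)-3-methylpent-2-en-4-yn-1-yl]oxy}diphenylsilane
Conditions: TBDPSCl, imidazole, CH2Cl2, 0 °C → rt
Reagents that add atoms: tert-butyl(chloro)diphenylsilane, CC(C)(C)[Si](Cl)(c1ccccc1)c1ccccc1
Why: Standard silylation of a primary allylic alcohol; the bulky silyl ether withstands the acidic aqueous cycloaddition medium, hydride and base, and later serves as the group that blocks the β face of ring A.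

Step 2
Reactants: 2 tert-butyl{[(2E)-3-methylpent-2-en-4-yn-1-yl]oxy}diphenylsilane
Product: 3 tert-butyl{[(2E)-3-methylpenta-2,4-dien-1-yl]oxy}diphenylsilane
Conditions: H2 (1 atm), Pd/CaCO3 poisoned with Pb(OAc)2 (Lindlar catalyst), quinoline, hexane/EtOAc, rt, stopped after 1 equiv H2
Reagents that add atoms: none
Why: Lindlar semi-hydrogenation of the terminal alkyne of a conjugated enyne should stop at the diene when hydrogen uptake is limited; the E trisubstituted alkene is not touched, so the diene can reach the s-cis form with its oxymethyl group outside.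

Step 3
Reactants: 3 tert-butyl{[(2E)-3-methylpenta-2,4-dien-1-yl]oxy}diphenylsilane; 4 (2E)-4-methylpent-2-enal
Product: 5 (1R,2R,6R)-2-({[tert-butyl(diphenyl)silyl]oxy}methyl)-3-methyl-6-(propan-2-yl)cyclohex-3-ene-1-carbaldehyde
Conditions: (5S)-5-benzyl-2,2,3-trimethylimidazolidin-4-one·HCl (20 mol%), MeCN/H2O (95:5), 0 °C → rt
Reagents that add atoms: none
Why: Organocatalytic asymmetric Diels–Alder reaction through the unsaturated iminium ion of 4; the benzyl group of the catalyst should leave open the face that is si at C1 and re at C14, the E enal gives the C1/C14 trans relation, and the endo approach to the E diene terminus gives the C1/C10 cis relation. The unsubstituted terminus C13 should bond to the β-carbon C14, as directed by the C10 substituent, so that C10 bonds to C1.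

Step 4
Reactants: 5 (1R,2R,6R)-2-({[tert-butyl(diphenyl)silyl]oxy}methyl)-3-methyl-6-(propan-2-yl)cyclohex-3-ene-1-carbaldehyde
Product: 6 tert-butyl{[6-ethenyl-2-methyl-5-(propan-2-yl)cyclohex-2-en-1-yl]methoxy}diphenylsilane (ring A configuration of 5)
Conditions: Ph3PCH3Br, KN(SiMe3)2, THF, −78 → 0 °C
Reagents that add atoms: methyltriphenylphosphonium bromide, C[P+](c1ccccc1)(c1ccccc1)c1ccccc1.[Br-]
Why: Wittig methylenation; the unstabilised ylide adds to the aldehyde at low temperature faster than it can epimerise C1, and it turns C2 into the vinyl arm needed for metathesis.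

Step 5
Reactants: 6 tert-butyl{[6-ethenyl-2-methyl-5-(propan-2-yl)cyclohex-2-en-1-yl]methoxy}diphenylsilane
Product: 7 tert-butyl{[3-ethenyl-1-methyl-4-(propan-2-yl)-7-oxabicyclo[4.1.0]heptan-2-yl]methoxy}diphenylsilane (11α,12α-epoxide, oxirane trans to the C10 arm)
Conditions: mCPBA (1.05 equiv), CH2Cl2, −20 → 0 °C
Reagents that add atoms: 3-chloroperoxybenzoic acid, OOC(=O)c1cccc(Cl)c1
Why: Prilezhaev epoxidation; the trisubstituted ring alkene reacts far faster than the vinyl group, and the C10 silyloxymethyl arm, held pseudoaxial by allylic strain with the C11 methyl, shields the β face so that oxygen is delivered to the α face.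

Step 6
Reactants: 7 tert-butyl{[3-ethenyl-1-methyl-4-(propan-2-yl)-7-oxabicyclo[4.1.0]heptan-2-yl]methoxy}diphenylsilane
Product: 8 2-({[tert-butyl(diphenyl)silyl]oxy}methyl)-3-ethenyl-1-methyl-4-(propan-2-yl)cyclohexan-1-ol (C11 hydroxyl α, methyl β)
Conditions: LiEt3BH, THF, 0 °C → rt; then H2O
Reagents that add atoms: none
Why: SN2 hydride opening at the less substituted C12, which is also the trans-diaxial (Fürst–Plattner) mode in the favoured half-chair, leaves the oxygen on C11; the C11 configuration is therefore that of the epoxide face set in step 5.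

Step 7
Reactants: 8 2-({[tert-butyl(diphenyl)silyl]oxy}methyl)-3-ethenyl-1-methyl-4-(propan-2-yl)cyclohexan-1-ol
Product: 9 tert-butyl{[2-ethenyl-6-(methoxymethoxy)-6-methyl-3-(propan-2-yl)cyclohexyl]methoxy}diphenylsilane
Conditions: MOMCl, i-Pr2NEt, Bu4NI (cat.), ClCH2CH2Cl, 60 °C
Reagents that add atoms: chloromethyl methyl ether, COCCl
Why: Acetal protection of a hindered tertiary alcohol with the iodide-activated chloromethyl ether; the small acetal survives fluoride, carbonate bases, oxidants and metathesis and prevents retro-aldol cleavage once C9 is a ketone.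

Step 8
Reactants: 9 tert-butyl{[2-ethenyl-6-(methoxymethoxy)-6-methyl-3-(propan-2-yl)cyclohexyl]methoxy}diphenylsilane
Product: 10 [2-ethenyl-6-(methoxymethoxy)-6-methyl-3-(propan-2-yl)cyclohexyl]methanol
Conditions: Bu4NF, THF, rt
Reagents that add atoms: none
Why: Fluoride cleavage of the silyl ether frees the C9 hydroxyl; the acetal and the vinyl group are inert.

Step 9
Reactants: 10 [2-ethenyl-6-(methoxymethoxy)-6-methyl-3-(propan-2-yl)cyclohexyl]methanol
Product: 11 2-ethenyl-6-(methoxymethoxy)-6-methyl-3-(propan-2-yl)cyclohexane-1-carbaldehyde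
Conditions: Dess–Martin periodinane, pyridine, CH2Cl2, 0 °C → rt
Reagents that add atoms: none
Why: Dess–Martin oxidation under buffered, non-basic conditions gives the α-branched β-alkoxy aldehyde without epimerising C10 or eliminating the C11 ether.

Step 10
Reactants: 11 2-ethenyl-6-(methoxymethoxy)-6-methyl-3-(propan-2-yl)cyclohexane-1-carbaldehyde; 12 methyl phenyl sulfone
Product: 13 1-[2-ethenyl-6-(methoxymethoxy)-6-methyl-3-(propan-2-yl)cyclohexyl]-2-(phenylsulfonyl)ethan-1-ol (both C9 epimers)
Conditions: 12, n-BuLi, THF, −78 °C; then 11, −78 °C; then H2O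
Reagents that add atoms: none
Why: Addition of the α-sulfonyl carbanion to the aldehyde forms the C5–C9 bond; the soft, moderately basic nucleophile adds at −78 °C faster than it enolises the aldehyde, and the new carbinol centre is oxidised away in the next step.

Step 11
Reactants: 13 1-[2-ethenyl-6-(methoxymethoxy)-6-methyl-3-(propan-2-yl)cyclohexyl]-2-(phenylsulfonyl)ethan-1-ol
Product: 14 1-[2-ethenyl-6-(methoxymethoxy)-6-methyl-3-(propan-2-yl)cyclohexyl]-2-(phenylsulfonyl)ethan-1-one
Conditions: Dess–Martin periodinane, pyridine, CH2Cl2, rt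
Reagents that add atoms: none
Why: Dess–Martin oxidation of the β-hydroxy sulfone gives the β-keto sulfone, whose C5–H is now by far the most acidic hydrogen and protects C10 in the basic steps that follow.

Step 12
Reactants: 14 1-[2-ethenyl-6-(methoxymethoxy)-6-methyl-3-(propan-2-yl)cyclohexyl]-2-(phenylsulfonyl)ethan-1-one; 15 3-bromo-2-methylprop-1-ene
Product: 16 1-[2-ethenyl-6-(methoxymethoxy)-6-methyl-3-(propan-2-yl)cyclohexyl]-4-methyl-2-(phenylsulfonyl)pent-4-en-1-one (both C5 epimers)
Conditions: K2CO3, acetone, rt → 40 °C
Reagents that add atoms: none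
Why: C-alkylation of a β-keto sulfone enolate with an allylic bromide under carbonate conditions installs C4, C3 and the C3 methyl; the C5 configuration is of no consequence.

Step 13
Reactants: 16 1-[2-ethenyl-6-(methoxymethoxy)-6-methyl-3-(propan-2-yl)cyclohexyl]-4-methyl-2-(phenylsulfonyl)pent-4-en-1-one
Product: 17 8-(methoxymethoxy)-3,8-dimethyl-5-(phenylsulfonyl)-11-(propan-2-yl)bicyclo[5.4.0]undec-2-en-6-one (cis-fused; target numbering: C9 ketone, C5 sulfone, Z C2=C3)
Conditions: second-generation Grubbs catalyst (H2IMes)(PCy3)Cl2Ru=CHPh (5–10 mol%), toluene (2 mM), 80 °C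
Reagents that add atoms: none
Why: Ring-closing metathesis; the ruthenium alkylidene should load on the vinyl group and close onto the 1,1-disubstituted alkene, the cis arrangement of the two arms on ring A allows the cis-fused seven-membered ring, and in this ring the new C2=C3 bond can only be Z.

Step 14
Reactants: 17 8-(methoxymethoxy)-3,8-dimethyl-5-(phenylsulfonyl)-11-(propan-2-yl)bicyclo[5.4.0]undec-2-en-6-one; 18 2-(chloromethyl)-3-(trimethylsilyl)prop-1-ene
Product: 19 8-(methoxymethoxy)-3,8-dimethyl-5-(phenylsulfonyl)-11-(propan-2-yl)-5-{2-[(trimethylsilyl)methyl]prop-2-en-1-yl}bicyclo[5.4.0]undec-2-en-6-one (either C5 epimer)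
Conditions: Cs2CO3, Bu4NI (cat.), DMF, rt → 50 °C
Reagents that add atoms: none
Why: Alkylation of the cyclic β-keto sulfone enolate with the allylic iodide formed in situ (Finkelstein exchange), the known way to 2-allyl-2-sulfonylcycloalkanones; the carbonate base is too weak to enolise the product toward C10.

Step 15
Reactants: 19 8-(methoxymethoxy)-3,8-dimethyl-5-(phenylsulfonyl)-11-(propan-2-yl)-5-{2-[(trimethylsilyl)methyl]prop-2-en-1-yl}bicyclo[5.4.0]undec-2-en-6-one
Product: 22 (2Z)-11-(methoxymethoxy)-3,11-dimethyl-7-methylidene-5-(phenylsulfonyl)-14-(propan-2-yl)bicyclo[8.4.0]tetradec-2-en-9-one (C5 epimers), via bicyclic C9 alkoxide 20 (not isolated), via C5 sulfonyl carbanion 21 (not isolated)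
Conditions: Bu4NF·3H2O (1.2 equiv), THF, −20 → 0 °C; then pH 7 phosphate buffer
Reagents that add atoms: none
Why: Fluoride attacks silicon of 19 and the allyl nucleophile so released adds to the neighbouring C9 carbonyl, forming C8–C9 and the alkoxide 20; this closure is 5-exo-trig (ring C5–C6–C7–C8–C9) and, the allyl unit being symmetric about C7, either terminus gives the same carbinol. Alkoxide 20 then breaks the C5–C9 bond in a retro-aldol-type fragmentation, driven by relief of the two adjacent fully substituted centres and by formation of the sulfone-stabilised carbanion 21, so the ten-membered ring is not cyclised end to end but arises by opening the bond shared by the five- and seven-membered rings. The closest known reaction type is the fluoride-induced three-carbon ring expansion of 2-sulfonylcycloalkanones alkylated with 2-[(trimethylsilyl)methyl]allyl halides, which gives 3-methylene-5-sulfonylcycloalkanones. No stereocentre of 30 is created: C9 returns to sp2 and C5 is a removable sulfone centre, so both C5 epimers of 19 converge. The step needs carbonyl addition ahead of protodesilylation, which the intramolecular five-membered delivery secures, and fragmentation ahead of hydroxide attack on the non-enolisable keto sulfone. Carbanion 21 is a stronger base than the enolates of the new ketone, so C8–H and C10–H are not protected by relative acidity; they are protected kinetically by the water of the fluoride hydrate, which protonates 21 as it forms, by the low temperature and by the immediate buffered quench, which together limit enolisation toward C8 (conjugation of the C7 methylene) and toward C10 (epimerisation and loss of the C11 ether).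

Step 16
Reactants: 22 (2Z)-11-(methoxymethoxy)-3,11-dimethyl-7-methylidene-5-(phenylsulfonyl)-14-(propan-2-yl)bicyclo[8.4.0]tetradec-2-en-9-one
Product: 23 (2Z,9R)-11-(methoxymethoxy)-3,11-dimethyl-7-methylidene-5-(phenylsulfonyl)-14-(propan-2-yl)bicyclo[8.4.0]tetradec-2-en-9-ol (C5 epimers)
Conditions: (S)-2-methyl-CBS-oxazaborolidine (20 mol%), catecholborane, toluene, −78 °C
Reagents that add atoms: none
Why: Corey–Bakshi–Shibata reduction; with the branched C10 side as the large group and the C8 methylene as the small one, the (S)-catalyst should deliver hydride to give the 9R carbinol, and catecholborane at −78 °C should neither hydroborate the alkenes nor isomerise the β,γ-unsaturated ketone.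

Step 17
Reactants: 23 (2Z,9R)-11-(methoxymethoxy)-3,11-dimethyl-7-methylidene-5-(phenylsulfonyl)-14-(propan-2-yl)bicyclo[8.4.0]tetradec-2-en-9-ol
Product: 24 (2Z,9R)-11-(methoxymethoxy)-3,11-dimethyl-7-methylidene-14-(propan-2-yl)bicyclo[8.4.0]tetradec-2-en-9-ol
Conditions: 6% Na(Hg), Na2HPO4, MeOH/THF, −20 °C
Reagents that add atoms: none
Why: Reductive desulfonylation by electron transfer replaces the C5 sulfone by hydrogen and merges the C5 epimers; the phosphate buffer keeps methoxide from isomerising the alkenes.

Step 18
Reactants: 24 (2Z,9R)-11-(methoxymethoxy)-3,11-dimethyl-7-methylidene-14-(propan-2-yl)bicyclo[8.4.0]tetradec-2-en-9-ol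
Product: 25 (2Z,9R)-11-(methoxymethoxy)-3,11-dimethyl-7-methylidene-14-(propan-2-yl)bicyclo[8.4.0]tetradec-2-en-9-yl acetate
Conditions: Ac2O, pyridine, DMAP (cat.), CH2Cl2, rt
Reagents that add atoms: acetic anhydride, CC(=O)OC(C)=O
Why: Acetylation installs the final C9 ester, which also protects this carbinol during the oxidations at C6 and deactivates the C8 hydrogens toward allylic oxidation.

Step 19
Reactants: 25 (2Z,9R)-11-(methoxymethoxy)-3,11-dimethyl-7-methylidene-14-(propan-2-yl)bicyclo[8.4.0]tetradec-2-en-9-yl acetate
Product: 26 (2Z,9R)-11-hydroxy-3,11-dimethyl-7-methylidene-14-(propan-2-yl)bicyclo[8.4.0]tetradec-2-en-9-yl acetate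
Conditions: Me2BBr, CH2Cl2, −78 °C; then THF/H2O
Reagents that add atoms: none
Why: Boron-bromide cleavage of the methoxymethyl acetal at −78 °C attacks the O–CH2–O carbon and not C11, so no tertiary cation is formed and the acetate and both alkenes are spared; it is done here, before any allylic oxygen is present.

Step 20
Reactants: 26 (2Z,9R)-11-hydroxy-3,11-dimethyl-7-methylidene-14-(propan-2-yl)bicyclo[8.4.0]tetradec-2-en-9-yl acetate
Product: 27 (2Z,9R)-6,11-dihydroxy-3,11-dimethyl-7-methylidene-14-(propan-2-yl)bicyclo[8.4.0]tetradec-2-en-9-yl acetate (C6 epimers)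
Conditions: SeO2 (0.3 equiv), t-BuOOH, CH2Cl2, 0 °C → rt
Reagents that add atoms: selenium dioxide, O=[Se]=O; tert-butyl hydroperoxide, CC(C)(C)OO
Why: Selenium dioxide allylic hydroxylation (ene reaction at the unhindered C16 terminus, then [2,3]-sigmatropic shift) returns the double bond to the exocyclic position and puts oxygen on C6; C8 is deactivated by the acetoxy-bearing C9, and the ring alkene should be slower because selenium would have to bond to C2, next to the branched C1.

Step 21
Reactants: 27 (2Z,9R)-6,11-dihydroxy-3,11-dimethyl-7-methylidene-14-(propan-2-yl)bicyclo[8.4.0]tetradec-2-en-9-yl acetate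
Product: 28 (2Z,9R)-11-hydroxy-3,11-dimethyl-7-methylidene-6-oxo-14-(propan-2-yl)bicyclo[8.4.0]tetradec-2-en-9-yl acetate
Conditions: Dess–Martin periodinane, pyridine, CH2Cl2, 0 °C
Reagents that add atoms: none
Why: Dess–Martin oxidation merges both C6 epimers into one α-methylene ketone; the tertiary C11 alcohol cannot be oxidised.

Step 22
Reactants: 28 (2Z,9R)-11-hydroxy-3,11-dimethyl-7-methylidene-6-oxo-14-(propan-2-yl)bicyclo[8.4.0]tetradec-2-en-9-yl acetate
Product: 29 (2Z,6R,9R)-6,11-dihydroxy-3,11-dimethyl-7-methylidene-14-(propan-2-yl)bicyclo[8.4.0]tetradec-2-en-9-yl acetate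
Conditions: (S)-2-methyl-CBS-oxazaborolidine (20 mol%), catecholborane (2.5 equiv), toluene, −78 °C
Reagents that add atoms: none
Why: Corey–Bakshi–Shibata 1,2-reduction of the enone; the alkenyl C7 acts as the large group and the C5 methylene as the small one, so the (S)-catalyst should give the 6R allylic alcohol independently of the remote ring A centres, and at −78 °C the catalysed carbonyl addition should outrun uncatalysed conjugate reduction by catecholborane, which also leaves the acetate alone.

Step 23
Reactants: 29 (2Z,6R,9R)-6,11-dihydroxy-3,11-dimethyl-7-methylidene-14-(propan-2-yl)bicyclo[8.4.0]tetradec-2-en-9-yl acetate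
Product: 30 (1S,2Z,6R,9R,10S,11R,14R)-11-hydroxy-3,11-dimethyl-7-methylidene-14-(propan-2-yl)bicyclo[8.4.0]tetradec-2-ene-6,9-diyl diacetate
Conditions: Ac2O, pyridine, DMAP (cat.), CH2Cl2, 0 °C
Reagents that add atoms: acetic anhydride, CC(=O)OC(C)=O
Why: Acetylation of the secondary allylic alcohol; the hindered tertiary C11 alcohol is not acylated under these mild conditions, which completes the target.

## Compound list

1 | (2E)-3-methylpent-2-en-4-yn-1-ol | C#C/C(C)=C/CO | starting material
2 | tert-butyl{[(2E)-3-methylpent-2-en-4-yn-1-yl]oxy}diphenylsilane | C#C/C(C)=C/CO[Si](c1ccccc1)(c1ccccc1)C(C)(C)C | intermediate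
3 | tert-butyl{[(2E)-3-methylpenta-2,4-dien-1-yl]oxy}diphenylsilane | C=C/C(C)=C/CO[Si](c1ccccc1)(c1ccccc1)C(C)(C)C | intermediate
4 | (2E)-4-methylpent-2-enal | CC(C)/C=C/C=O | starting material
5 | (1R,2R,6R)-2-({[tert-butyl(diphenyl)silyl]oxy}methyl)-3-methyl-6-(propan-2-yl)cyclohex-3-ene-1-carbaldehyde (formyl cis to the silyloxymethyl arm, trans to isopropyl) | O=C[C@H]1[C@@H](CO[Si](c2ccccc2)(c2ccccc2)C(C)(C)C)C(C)=CC[C@@H]1C(C)C | intermediate
6 | tert-butyl{[6-ethenyl-2-methyl-5-(propan-2-yl)cyclohex-2-en-1-yl]methoxy}diphenylsilane (vinyl and silyloxymethyl β, isopropyl α) | C=C[C@H]1[C@@H](CO[Si](c2ccccc2)(c2ccccc2)C(C)(C)C)C(C)=CC[C@@H]1C(C)C | intermediate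
7 | tert-butyl{[3-ethenyl-1-methyl-4-(propan-2-yl)-7-oxabicyclo[4.1.0]heptan-2-yl]methoxy}diphenylsilane (11α,12α-epoxide) | C=C[C@H]1[C@@H](CO[Si](c2ccccc2)(c2ccccc2)C(C)(C)C)[C@]3(C)O[C@@H]3C[C@@H]1C(C)C | intermediate
8 | 2-({[tert-butyl(diphenyl)silyl]oxy}methyl)-3-ethenyl-1-methyl-4-(propan-2-yl)cyclohexan-1-ol (C11 hydroxyl α, methyl β) | C=C[C@H]1[C@@H](CO[Si](c2ccccc2)(c2ccccc2)C(C)(C)C)[C@](C)(O)CC[C@@H]1C(C)C | intermediate
9 | tert-butyl{[2-ethenyl-6-(methoxymethoxy)-6-methyl-3-(propan-2-yl)cyclohexyl]methoxy}diphenylsilane | C=C[C@H]1[C@@H](CO[Si](c2ccccc2)(c2ccccc2)C(C)(C)C)[C@](C)(OCOC)CC[C@@H]1C(C)C | intermediate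
10 | [2-ethenyl-6-(methoxymethoxy)-6-methyl-3-(propan-2-yl)cyclohexyl]methanol | C=C[C@H]1[C@@H](CO)[C@](C)(OCOC)CC[C@@H]1C(C)C | intermediate
11 | 2-ethenyl-6-(methoxymethoxy)-6-methyl-3-(propan-2-yl)cyclohexane-1-carbaldehyde | C=C[C@H]1[C@@H](C=O)[C@](C)(OCOC)CC[C@@H]1C(C)C | intermediate
12 | methyl phenyl sulfone | CS(=O)(=O)c1ccccc1 | starting material
13 | 1-[2-ethenyl-6-(methoxymethoxy)-6-methyl-3-(propan-2-yl)cyclohexyl]-2-(phenylsulfonyl)ethan-1-ol (C9 epimers) | C=C[C@H]1[C@@H](C(O)CS(=O)(=O)c2ccccc2)[C@](C)(OCOC)CC[C@@H]1C(C)C | intermediate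
14 | 1-[2-ethenyl-6-(methoxymethoxy)-6-methyl-3-(propan-2-yl)cyclohexyl]-2-(phenylsulfonyl)ethan-1-one | C=C[C@H]1[C@@H](C(=O)CS(=O)(=O)c2ccccc2)[C@](C)(OCOC)CC[C@@H]1C(C)C | intermediate
15 | 3-bromo-2-methylprop-1-ene | C=C(C)CBr | starting material
16 | 1-[2-ethenyl-6-(methoxymethoxy)-6-methyl-3-(propan-2-yl)cyclohexyl]-4-methyl-2-(phenylsulfonyl)pent-4-en-1-one (C5 epimers) | C=C[C@H]1[C@@H](C(=O)C(CC(C)=C)S(=O)(=O)c2ccccc2)[C@](C)(OCOC)CC[C@@H]1C(C)C | intermediate
17 | 8-(methoxymethoxy)-3,8-dimethyl-5-(phenylsulfonyl)-11-(propan-2-yl)bicyclo[5.4.0]undec-2-en-6-one (cis-fused, Z alkene, C5 epimers) | O=C1[C@@H]2[C@H](/C=C(/C)CC1S(=O)(=O)c1ccccc1)[C@@H](C(C)C)CC[C@@]2(C)OCOC | intermediate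
18 | 2-(chloromethyl)-3-(trimethylsilyl)prop-1-ene | C=C(CCl)C[Si](C)(C)C | starting material
19 | 8-(methoxymethoxy)-3,8-dimethyl-5-(phenylsulfonyl)-11-(propan-2-yl)-5-{2-[(trimethylsilyl)methyl]prop-2-en-1-yl}bicyclo[5.4.0]undec-2-en-6-one (either C5 epimer) | O=C1[C@@H]2[C@H](/C=C(/C)CC1(CC(=C)C[Si](C)(C)C)S(=O)(=O)c1ccccc1)[C@@H](C(C)C)CC[C@@]2(C)OCOC | intermediate
20 | tetrabutylammonium C9 alkoxide of the 5-exo adduct (C8–C9 bonded; five-membered ring C5–C6–C7–C8–C9 fused to the seven-membered ring) | [O-]C13[C@@H]2[C@H](/C=C(/C)CC1(CC(=C)C3)S(=O)(=O)c1ccccc1)[C@@H](C(C)C)CC[C@@]2(C)OCOC.CCCC[N+](CCCC)(CCCC)CCCC | intermediate (not isolated)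
21 | C5 sulfonyl carbanion of the ring-expanded ketone (tetrabutylammonium salt) | C=C1CC(=O)[C@@H]2[C@H](/C=C(/C)C[C-](C1)S(=O)(=O)c1ccccc1)[C@@H](C(C)C)CC[C@@]2(C)OCOC.CCCC[N+](CCCC)(CCCC)CCCC | intermediate (not isolated)
22 | (2Z)-11-(methoxymethoxy)-3,11-dimethyl-7-methylidene-5-(phenylsulfonyl)-14-(propan-2-yl)bicyclo[8.4.0]tetradec-2-en-9-one (C5 epimers) | C=C1CC(=O)[C@@H]2[C@H](/C=C(/C)CC(C1)S(=O)(=O)c1ccccc1)[C@@H](C(C)C)CC[C@@]2(C)OCOC | intermediate
23 | (2Z,9R)-11-(methoxymethoxy)-3,11-dimethyl-7-methylidene-5-(phenylsulfonyl)-14-(propan-2-yl)bicyclo[8.4.0]tetradec-2-en-9-ol (C5 epimers) | C=C1C[C@@H](O)[C@@H]2[C@H](/C=C(/C)CC(C1)S(=O)(=O)c1ccccc1)[C@@H](C(C)C)CC[C@@]2(C)OCOC | intermediate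
24 | (2Z,9R)-11-(methoxymethoxy)-3,11-dimethyl-7-methylidene-14-(propan-2-yl)bicyclo[8.4.0]tetradec-2-en-9-ol | C=C1C[C@@H](O)[C@@H]2[C@H](/C=C(/C)CCC1)[C@@H](C(C)C)CC[C@@]2(C)OCOC | intermediate
25 | (2Z,9R)-11-(methoxymethoxy)-3,11-dimethyl-7-methylidene-14-(propan-2-yl)bicyclo[8.4.0]tetradec-2-en-9-yl acetate | C=C1C[C@@H](OC(C)=O)[C@@H]2[C@H](/C=C(/C)CCC1)[C@@H](C(C)C)CC[C@@]2(C)OCOC | intermediate
26 | (2Z,9R)-11-hydroxy-3,11-dimethyl-7-methylidene-14-(propan-2-yl)bicyclo[8.4.0]tetradec-2-en-9-yl acetate | C=C1C[C@@H](OC(C)=O)[C@@H]2[C@H](/C=C(/C)CCC1)[C@@H](C(C)C)CC[C@@]2(C)O | intermediate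
27 | (2Z,9R)-6,11-dihydroxy-3,11-dimethyl-7-methylidene-14-(propan-2-yl)bicyclo[8.4.0]tetradec-2-en-9-yl acetate (C6 epimers) | C=C1C[C@@H](OC(C)=O)[C@@H]2[C@H](/C=C(/C)CCC1O)[C@@H](C(C)C)CC[C@@]2(C)O | intermediate
28 | (2Z,9R)-11-hydroxy-3,11-dimethyl-7-methylidene-6-oxo-14-(propan-2-yl)bicyclo[8.4.0]tetradec-2-en-9-yl acetate | C=C1C[C@@H](OC(C)=O)[C@@H]2[C@H](/C=C(/C)CCC1=O)[C@@H](C(C)C)CC[C@@]2(C)O | intermediate
29 | (2Z,6R,9R)-6,11-dihydroxy-3,11-dimethyl-7-methylidene-14-(propan-2-yl)bicyclo[8.4.0]tetradec-2-en-9-yl acetate | C=C1C[C@@H](OC(C)=O)[C@@H]2[C@H](/C=C(/C)CC[C@H]1O)[C@@H](C(C)C)CC[C@@]2(C)O | intermediate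
30 | (1S,2Z,6R,9R,10S,11R,14R)-11-hydroxy-3,11-dimethyl-7-methylidene-14-(propan-2-yl)bicyclo[8.4.0]tetradec-2-ene-6,9-diyl diacetate | C=C1C[C@@H](OC(C)=O)[C@@H]2[C@H](/C=C(/C)CC[C@H]1OC(C)=O)[C@@H](C(C)C)CC[C@@]2(C)O | target

## Step count and least certain steps

Total: 23 steps. Longest linear sequence: 23 steps, from 1 to 30; compounds 4, 12, 15 and 18 are used as purchased.

**Step 15 (key step).** Three processes may divert it:
- protodesilylation of the allylsilane before the C8–C9 bond forms, if the hindered C9 carbonyl is slow to accept the allyl group;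
- cleavage of the non-enolisable keto sulfone by hydroxide or fluoride attack at C9;
- after fragmentation, enolisation of the new ketone by carbanion 21 or by hydroxide, leading to migration of the C7 methylene into conjugation, epimerisation at C10 or elimination of the C11 ether.

Fallback: setting out from 19, the allyl transfer and the fragmentation would be separated. TiCl4 (CH2Cl2, −78 °C) should bring about an intramolecular Hosomi–Sakurai addition of the allylsilane to the chelated keto sulfone and give the bicyclic C9 carbinol F1, which is isolated. KN(SiMe3)2 (THF, −78 °C) would then generate the alkoxide 20 in the absence of hydroxide. It should fragment to 21, and a quench with AcOH at −78 °C returns to the route at 22.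

**Step 20 (allylic oxidation).** The selenium oxidant may attack the more electron-rich ring alkene instead of the methylene, oxidising the C3 methyl or C4, or it may abstract hydrogen from C8.

Fallback: setting out from 26, the ring alkene would be masked first. One equivalent of mCPBA (CH2Cl2, −20 °C) should epoxidise the trisubstituted C2=C3 bond in preference to the methylene, by the same reactivity order that causes the problem, and give the 2,3-epoxide F2. The SeO2/t-BuOOH oxidation then has a single alkene to act on and should give the epoxy C6 alcohol F3. Stereospecific deoxygenation (Ph3P=Se, CF3CO2H, CH2Cl2; episelenide extrusion with retention) restores the Z alkene and returns to the route at 27.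

**Step 3 (Diels–Alder).** The β-branched enal may react slowly with an acyclic diene under iminium catalysis. The C11 methyl directs against the C10 substituent, so some of the regioisomer with C10 bonded to C14 may form. Endo selectivity and enantioselectivity may be eroded.

Fallback: setting out from 3, an auxiliary-controlled, Lewis-acid-promoted cycloaddition would be used. (2E)-4-Methylpent-2-enoic acid is attached to (4S)-4-benzyl-1,3-oxazolidin-2-one (pivaloyl chloride, Et3N; then the lithiated oxazolidinone) to give the N-enoyl oxazolidinone F4. Et2AlCl (CH2Cl2, −40 °C) with 3 should give the endo imide adduct F5 through the chelated s-cis imide, whose benzyl group screens the face opposite to the one needed. LiBH4 (THF, MeOH, 0 °C) removes the auxiliary and gives the primary alcohol F6, and Dess–Martin oxidation returns to the route at 5.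

**Step 16 (C9 reduction).** The conformation of the ten-membered ketone may direct hydride to the face opposite to the one the catalyst favours (mismatched double stereodifferentiation), and the β,γ-unsaturated ketone may isomerise during a slow reduction.

Fallback: setting out from 22, the reduction would be run under substrate control (NaBH4, CeCl3·7H2O, MeOH, −78 °C; Luche conditions). Should this give the (9S) alcohol F7, a Mitsunobu inversion (4-nitrobenzoic acid, PPh3, DIAD, toluene) would give the (9R) 4-nitrobenzoate F8, and methanolysis (K2CO3, MeOH) returns to the route at 23.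

## Further compounds

F1 | step 15 | bicyclic C9 carbinol from Hosomi–Sakurai cyclisation of 19 (neutral form of 20) | OC13[C@@H]2[C@H](/C=C(/C)CC1(CC(=C)C3)S(=O)(=O)c1ccccc1)[C@@H](C(C)C)CC[C@@]2(C)OCOC
F2 | step 20 | 2,3-epoxide of 26 (cis-oxirane from the Z alkene; face not predicted, one diastereomer drawn) | C=C1C[C@@H](OC(C)=O)[C@@H]2[C@H]([C@H]3O[C@@]3(C)CCC1)[C@@H](C(C)C)CC[C@@]2(C)O
F3 | step 20 | 2,3-epoxy C6 alcohol (C6 epimers) | C=C1C[C@@H](OC(C)=O)[C@@H]2[C@H]([C@H]3O[C@@]3(C)CCC1O)[C@@H](C(C)C)CC[C@@]2(C)O
F4 | step 3 | (4S)-4-benzyl-3-[(2E)-4-methylpent-2-enoyl]-1,3-oxazolidin-2-one | CC(C)/C=C/C(=O)N1C(=O)OC[C@@H]1Cc1ccccc1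
F5 | step 3 | N-acyl oxazolidinone Diels–Alder adduct (ring A configuration of 5) | O=C(N1C(=O)OC[C@@H]1Cc1ccccc1)[C@H]1[C@@H](CO[Si](c2ccccc2)(c2ccccc2)C(C)(C)C)C(C)=CC[C@@H]1C(C)C
F6 | step 3 | [2-({[tert-butyl(diphenyl)silyl]oxy}methyl)-3-methyl-6-(propan-2-yl)cyclohex-3-en-1-yl]methanol (ring A configuration of 5) | OC[C@H]1[C@@H](CO[Si](c2ccccc2)(c2ccccc2)C(C)(C)C)C(C)=CC[C@@H]1C(C)C
F7 | step 16 | (9S) epimer of 23 | C=C1C[C@H](O)[C@@H]2[C@H](/C=C(/C)CC(C1)S(=O)(=O)c1ccccc1)[C@@H](C(C)C)CC[C@@]2(C)OCOC
F8 | step 16 | (9R) 4-nitrobenzoate of 23 | C=C1C[C@@H](OC(=O)c3ccc(cc3)[N+](=O)[O-])[C@@H]2[C@H](/C=C(/C)CC(C1)S(=O)(=O)c1ccccc1)[C@@H](C(C)C)CC[C@@]2(C)OCOC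
A1 | alternative 1 | ring A aldehyde, identical with 5 | O=C[C@H]1[C@@H](CO[Si](c2ccccc2)(c2ccccc2)C(C)(C)C)C(C)=CC[C@@H]1C(C)C
A2 | alternative 2 | thirteen-membered allyl (tributylstannyl)methyl ether (O links stannylated C9 to C20 on C11 of a C10=C11 ring A; C7 dioxolane, C6 silyl ether, Z C2=C3) | CC(C)[C@H]1CCC2=C[C@@H]1/C=C(/C)CC[C@@H](O[Si](C)(C)C(C)(C)C)C1(OCCO1)CC(OC2)[Sn](CCCC)(CCCC)CCCC
A3 | alternative 2 | ring-contracted ten-membered C9 alcohol with C11 methylene | CC(C)[C@H]1CCC(=C)[C@H]2[C@@H]1/C=C(/C)CC[C@@H](O[Si](C)(C)C(C)(C)C)C1(OCCO1)C[C@H]2O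
A4 | alternative 3 | cis-decalin C7 carbinol (C7 vinyl cis to C2 isopropenyl, C9 4-methoxybenzyl ether, C11 hydroxyl) | C=C[C@]1(O)C[C@@H](OCc3ccc(OC)cc3)[C@@H]2[C@H]([C@@H]1C(C)=C)[C@@H](C(C)C)CC[C@@]2(C)O
A5 | alternative 3 | ten-membered C7 ketone with Z C2=C3 alkene | O=C1C[C@@H](OCc3ccc(OC)cc3)[C@@H]2[C@H](/C=C(/C)CCC1)[C@@H](C(C)C)CC[C@@]2(C)O
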